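The numbers in the tables are simulated for substances that don't exist.

Look into the vessel and follow one molecule of starting material. It meets a fork: the free enzyme turns it into product, or the protic impurity takes it away.

| flask | starting material | protic impurity | free enzyme | temperature | remark | time |
|---|---|---|---|---|---|---|
| zeta | 0.081 M (in portions, 2) | 0.027 M | 5.4 µM | 20 °C | run made earlier; portions every 8.0 h |  |
| south-west | 0.054 M (in portions, 2) | 0.0270 M | 5.4 µM | 20 °C | the portions of starting material follow each other after 8.0 h, the first at the start | 15 h |
| south | 0.054 M | 0.0270 M | 10 µM | 35 °C | everything together at the start | 15 h |

zeta run (percent of the starting material charged)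

| time / h | product / % | starting material / % |
|---|---|---|
| 0.417 | 7.3 | 38.5 |
| 0.667 | 8.7 | 32.3 |
| 1.00 | 11.4 | 28.9 |
| 2.00 | 15.4 | 19.0 |
| 3.00 | 14.4 | 16.3 |
| 5.00 | 17.2 | 11.6 |

(standard deviation of a reading: 1 percentage point)

- the earlier runs do not show what temperature does; that part of a forecast is a guess
- no earlier run changes the charge of free enzyme; that part of a forecast is a guess

- which of the two ends with the higher amount of product, in percent of the starting material charged ("neither" if they lie within 2 percentage points) (south-west / south / neither)
- product at the end, in percent of the starting material charged, south-west
- product at the end, in percent of the starting material charged, south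

Fold the charges of south-west and south into one number; this reckoning is mine:

Q = c(protic impurity) / c(starting material, whole charge) = 0.0270 M / 0.054 M = 0.500

Read Q as the share of the charged starting material that the impurity claims, assuming one impurity molecule takes one molecule of starting material. Once the impurity is used up, product plus remaining starting material should therefore stand at

1 − Q = 50.0 % of the charge,

and that sum holds where the impurity wins its whole share; where it does not, the sum stands higher, so Q sets no cap on product by itself.

Test this on zeta, where Q is 0.333. For its first portion the sum should fall towards 16.7 %, and the reading at 5.00 h is 28.8 %, still above that limit.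

One number is not enough, though, since Q is equal in the two flasks and says nothing of the split. In zeta, the share of vanished starting material read as product is 0.635 up to 0.417 h, but 0.243 between 2.00 h and 5.00 h, lower as time passes. Early molecules have the better chance, so I commit to south, which has its whole charge present at the start.

The forecast names south, with 22 % for south-west and 52 % for south, and it warns: “The temperature and enzyme effects are guesses.”

The flask gives 16.8 % in south-west and 29.3 % in south, so south ends higher.

    free enzyme → unfolded enzyme (k = 1.40 × 10⁻⁶ s⁻¹, Ea = 180 kJ mol⁻¹)
    starting material + protic impurity → quenched substrate (k = 0.00370 M⁻¹ s⁻¹, Ea = 72.0 kJ mol⁻¹)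
    free enzyme → spent catalyst (k = 6.60 × 10⁻⁵ s⁻¹, Ea = 96.0 kJ mol⁻¹)
    starting material + free enzyme → product + free enzyme, rate k4*[starting material]^2.5*[free enzyme]/(1 + ([starting material]/Kh4)^2.5) (0.0640 M, k = 3800 M⁻²·⁵ s⁻¹, Ea = 20.0 kJ mol⁻¹)
    (constants at 20 °C)

Q is the number to hold against this. At 15.0 h south holds 29.3 % product and 20.7 % starting material, together 50.0 %, with the protic impurity, the limiting reagent of the loss, at 0 % of its own charge.

Now take a neighbour flask, south-west kept at 45 °C. Its amounts are held, so Q stays 0.500, and if the impurity wins its whole share the sum should be 50.0 %. The computed flask gives 1.92 % product and 48.1 % starting material, together 50.0 %.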